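**Plan**

- Retrosynthesis cuts, in this order: (a) the two gallate ester C–O bonds and all O–benzyl bonds; (b) the C8–C1' bond between ring A of the flavan and the diarylmethine carbon of the ring-opened unit (C1' = diarylmethine, C2' = carbinol, C3' = CH2 of its propane chain), the epoxide partner itself coming apart at the C3'–aryl bond; (c) the C2–C3 bond of ring C.
- Enabling feature: in ring C, C2 (benzylic and bonded to the ring oxygen O1) and C3 (carbinol) are neighbouring oxygen-bearing, carbonyl-derived carbons of like polarity, and C2 with ring B is a gallic acid unit. Ring C is therefore the retron of a reductive coupling between a gallate ester on O1 and an ortho CH2CHO group.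
- Forward order: a Claisen shift puts allyl (C4, C3) on ring A and frees O1; O1 ester; aldehyde; titanium coupling closes ring C as the 4H-chromene; C2/C3 are adjusted to the cis-flavan-3-ol; C8 bromide to aryllithium; opening of the upper epoxide; two gallates; hydrogenolysis.
- Helpers and their removal: ester oxidation level at C2 (taken down by hydroboration), the 3-ketone, Br at C8, TBS on O3 and 17 benzyl ethers.
- Stereochemistry: C2 from reagent-controlled hydroboration of the C2=C3 enol ether; C3 from substrate-controlled hydride reduction of the 3-ketone (cis); C2' from a Shi epoxidation; C1' relayed from it by invertive epoxide opening.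

Key step: step 5

Remark: 3,5-bis(benzyloxy)phenol, 3,4,5-tris(benzyloxy)benzoyl chloride, 3,4,5-tris(benzyloxy)benzaldehyde and 1,3,5-tris(benzyloxy)benzene are taken as purchasable benzyl-protected building blocks, and every phenol stays a benzyl ether until the last step.

**Route**

Step 1
Reactants: 1 3,5-bis(benzyloxy)phenol; 2 allyl bromide
Product: 3 1-(allyloxy)-3,5-bis(benzyloxy)benzene
Conditions: K2CO3, acetone, reflux
Reagents that add atoms: none
Why: Williamson O-allylation of the only free phenol, which places the future C3/C4 carbons on the oxygen that will become O1.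

Step 2
Reactants: 3 1-(allyloxy)-3,5-bis(benzyloxy)benzene
Product: 4 2-allyl-3,5-bis(benzyloxy)phenol
Conditions: N,N-diethylaniline, 200 °C
Reagents that add atoms: none
Why: Aromatic Claisen rearrangement; the two ortho positions are equivalent, so one 2-allylphenol should form, with O1 freed and C4/C3 (plus a sacrificial terminal CH2) on ring A.

Step 3
Reactants: 4 2-allyl-3,5-bis(benzyloxy)phenol; 5 3,4,5-tris(benzyloxy)benzoyl chloride
Product: 6 2-allyl-3,5-bis(benzyloxy)phenyl 3,4,5-tris(benzyloxy)benzoate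
Conditions: Et3N, DMAP (cat.), CH2Cl2, 0 °C → rt
Reagents that add atoms: none
Why: DMAP-catalysed acylation of the phenol; the ester carbonyl carbon is the future C2 and its aryl group the future ring B, held one oxidation level above the target.

Step 4
Reactants: 6 2-allyl-3,5-bis(benzyloxy)phenyl 3,4,5-tris(benzyloxy)benzoate
Product: 8 3,5-bis(benzyloxy)-2-(2-oxoethyl)phenyl 3,4,5-tris(benzyloxy)benzoate, via vicinal diol 7 (not isolated)
Conditions: OsO4 (cat.), NaIO4, 2,6-lutidine, dioxane–H2O, rt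
Reagents that add atoms: sodium periodate, [Na+].[O-]I(=O)(=O)=O, with catalytic osmium tetroxide, O=[Os](=O)(=O)=O, as oxygen carrier (oxygens of 7 and the aldehyde oxygen of 8)
Why: Lemieux–Johnson oxidation (dihydroxylation then periodate cleavage) should turn the terminal alkene into the C3 aldehyde without touching the ester or benzyl ethers, with 2,6-lutidine suppressing over-oxidation.

Step 5
Reactants: 8 3,5-bis(benzyloxy)-2-(2-oxoethyl)phenyl 3,4,5-tris(benzyloxy)benzoate
Product: 9 5,7-bis(benzyloxy)-2-[3,4,5-tris(benzyloxy)phenyl]-4H-chromene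
Conditions: TiCl3, Zn dust, DME, reflux (reagent pre-formed), slow addition of 8 at high dilution; K2CO3 (aq) work-up
Reagents that add atoms: none
Why: Low-valent titanium from TiCl3/Zn transfers an electron to the aldehyde carbon C3; the titanium-bound ketyl adds to the neighbouring aryl ester carbonyl C2, and the metal-bound pinacolate-type species is deoxygenated twice to the enol ether C2=C3, so two acceptor carbons of like polarity are joined (intramolecular McMurry coupling). The closest known reaction type is the titanium-induced oxo-ester cyclization that turns acyloxy carbonyl compounds into cyclic enol ethers and benzofurans. Ring C closes in a 6-exo-trig mode, the ketyl carbon C3 attacking the exocyclic C=O of the O1 ester through a six-membered titanium-bridged array. No stereocentre is formed: C2 and C3 are left trigonal on purpose so that steps 6 to 8 can set both under reagent and substrate control. The selectivity needed is intramolecular cross-coupling over aldehyde pinacol dimerization, aldol self-condensation and ester cleavage; the ortho placement of CH2CHO and the ester on ring A, the high electrophilicity of the aryl ester and slow addition at high dilution should secure it, and the basic work-up protects the acid-labile enol ether.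

Step 6
Reactants: 9 5,7-bis(benzyloxy)-2-[3,4,5-tris(benzyloxy)phenyl]-4H-chromene
Product: 11 (2R,3S)-5,7-bis(benzyloxy)-2-[3,4,5-tris(benzyloxy)phenyl]chroman-3-ol, via alkylborane 10 (not isolated)
Conditions: (−)-IpcBH2 (from (+)-α-pinene), THF, −25 °C; then NaOH (aq), H2O2, 0 °C → rt
Reagents that add atoms: (−)-isopinocampheylborane, C[C@H]1[C@H](B)C[C@@H]2C[C@H]1C2(C)C (hydrogen at C2; boron and the Ipc group stay only in 10); hydrogen peroxide, OO (oxygen at C3)
Why: Asymmetric hydroboration–oxidation adds H to C2 and B to C3 (β to O1, distal to the aryl group) on one face, then oxidizes C–B with retention, giving the 2,3-trans alcohol; the face, and with it 2R, is set by the reagent, the sense being assigned by analogy with 1-arylcycloalkenes, which this borane is known to convert into (1S,2R)-trans-2-arylcycloalkanols, the spatial counterpart of (2R,3S).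

Step 7
Reactants: 11 (2R,3S)-5,7-bis(benzyloxy)-2-[3,4,5-tris(benzyloxy)phenyl]chroman-3-ol
Product: 12 (2R)-5,7-bis(benzyloxy)-2-[3,4,5-tris(benzyloxy)phenyl]chroman-3-one
Conditions: Dess–Martin periodinane, CH2Cl2, rt
Reagents that add atoms: none
Why: Dess–Martin oxidation of the secondary alcohol under near-neutral conditions should give the flavan-3-one without epimerizing the enolizable C2.

Step 8
Reactants: 12 (2R)-5,7-bis(benzyloxy)-2-[3,4,5-tris(benzyloxy)phenyl]chroman-3-one
Product: 13 (2R,3R)-5,7-bis(benzyloxy)-2-[3,4,5-tris(benzyloxy)phenyl]chroman-3-ol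
Conditions: LiBH(s-Bu)3 (L-Selectride), THF, −78 °C; then H2O
Reagents that add atoms: none
Why: The bulky hydride should attack the C3 ketone from the face opposite the C2 aryl group, giving the 3-OH cis to the aryl group (3R) by substrate control, as is usual for benzylated flavan-3-ones.

Step 9
Reactants: 13 (2R,3R)-5,7-bis(benzyloxy)-2-[3,4,5-tris(benzyloxy)phenyl]chroman-3-ol
Product: 14 (2R,3R)-8-bromo-5,7-bis(benzyloxy)-2-[3,4,5-tris(benzyloxy)phenyl]chroman-3-ol
Conditions: NBS (1.0 equiv), CH2Cl2, −78 °C → rt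
Reagents that add atoms: N-bromosuccinimide, O=C1CCC(=O)N1Br
Why: Electrophilic aromatic bromination; C8 of ring A, flanked by O1 and the 7-benzyloxy group, is the most nucleophilic and least hindered position of a 5,7-di-O-benzyl flavan.

Step 10
Reactants: 14 (2R,3R)-8-bromo-5,7-bis(benzyloxy)-2-[3,4,5-tris(benzyloxy)phenyl]chroman-3-ol
Product: 15 tert-butyl{[(2R,3R)-8-bromo-5,7-bis(benzyloxy)-2-[3,4,5-tris(benzyloxy)phenyl]chroman-3-yl]oxy}dimethylsilane
Conditions: TBSCl, imidazole, DMF, rt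
Reagents that add atoms: tert-butyldimethylsilyl chloride, CC(C)(C)[Si](C)(C)Cl
Why: Silylation masks the 3-OH against the organolithium of step 14.

Step 11
Reactants: 16 3,4,5-tris(benzyloxy)benzaldehyde; 17 vinylmagnesium bromide
Product: 18 1-[3,4,5-tris(benzyloxy)phenyl]prop-2-en-1-ol (racemic)
Conditions: THF, 0 °C; NH4Cl (aq)
Reagents that add atoms: none
Why: Grignard 1,2-addition to the aldehyde; the racemic carbinol suffices because its stereocentre is erased in step 12.

Step 12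
Reactants: 18 1-[3,4,5-tris(benzyloxy)phenyl]prop-2-en-1-ol; 19 1,3,5-tris(benzyloxy)benzene (3 equiv)
Product: 20 (E)-1-[3,4,5-tris(benzyloxy)phenyl]-3-[2,4,6-tris(benzyloxy)phenyl]prop-1-ene
Conditions: H2SO4 on SiO2 (cat.), CH2Cl2, rt
Reagents that add atoms: none
Why: Dehydrative Friedel–Crafts allylation through the aryl-stabilized allyl cation formed by loss of water from 18; the symmetrical arene (three equivalent CH) attacks the terminal carbon to give the conjugated (E)-alkene, and the excess of 19 limits double alkylation.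

Step 13
Reactants: 20 (E)-1-[3,4,5-tris(benzyloxy)phenyl]-3-[2,4,6-tris(benzyloxy)phenyl]prop-1-ene
Product: 21 (2R,3R)-2-[3,4,5-tris(benzyloxy)phenyl]-3-[2,4,6-tris(benzyloxy)benzyl]oxirane
Conditions: D-fructose-derived Shi ketone (30 mol %), Oxone (2KHSO5·KHSO4·K2SO4), K2CO3, Bu4NHSO4, MeCN–dimethoxymethane/aq. Na2B4O7–Na2EDTA buffer (pH 10.5), 0 °C
Reagents that add atoms: potassium peroxymonosulfate (Oxone), [K+].[O-]S(=O)(=O)OO (epoxide oxygen, passed on through the dioxirane of the ketone catalyst)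
Why: Shi asymmetric epoxidation of a trans-disubstituted aryl alkene through the spiro dioxirane transition state should give the (R,R)-epoxide, the sense being that known for trans-β-alkylstyrenes, and the basic medium preserves the acid-labile epoxide.

Step 14
Reactants: 15 tert-butyl{[(2R,3R)-8-bromo-5,7-bis(benzyloxy)-2-[3,4,5-tris(benzyloxy)phenyl]chroman-3-yl]oxy}dimethylsilane; 21 (2R,3R)-2-[3,4,5-tris(benzyloxy)phenyl]-3-[2,4,6-tris(benzyloxy)benzyl]oxirane
Product: 23 (1R,2R)-1-{(2R,3R)-5,7-bis(benzyloxy)-3-[(tert-butyldimethylsilyl)oxy]-2-[3,4,5-tris(benzyloxy)phenyl]chroman-8-yl}-1-[3,4,5-tris(benzyloxy)phenyl]-3-[2,4,6-tris(benzyloxy)phenyl]propan-2-ol, via aryllithium 22 (not isolated)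
Conditions: t-BuLi (2 equiv), THF, −78 °C; then 21, BF3·OEt2, −78 → −40 °C; NaHCO3 (aq)
Reagents that add atoms: tert-butyllithium, [Li]C(C)(C)C (lithium of 22 only)
Why: Bromine–lithium exchange followed by BF3-assisted SN2 opening of the epoxide at its benzylic carbon, the electronically activated terminus; attack anti to the epoxide oxygen inverts the benzylic carbon, which becomes (R)-C1' (the descriptor stays R because the substituent priorities change), while C2' keeps the R configuration set in step 13.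

Step 15
Reactants: 23 (the silyl ether alcohol of step 14)
Product: 24 (2R,3R)-8-{(1R,2R)-2-hydroxy-1-[3,4,5-tris(benzyloxy)phenyl]-3-[2,4,6-tris(benzyloxy)phenyl]propyl}-5,7-bis(benzyloxy)-2-[3,4,5-tris(benzyloxy)phenyl]chroman-3-ol
Conditions: Bu4NF, THF, 0 °C → rt
Reagents that add atoms: none
Why: Fluoride-induced desilylation frees the second of the two secondary alcohols that carry the gallates.

Step 16
Reactants: 24 (the diol of step 15); 5 3,4,5-tris(benzyloxy)benzoyl chloride (3 equiv)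
Product: 25 (2R,3R)-8-{(1R,2R)-2-[3,4,5-tris(benzyloxy)benzoyloxy]-1-[3,4,5-tris(benzyloxy)phenyl]-3-[2,4,6-tris(benzyloxy)phenyl]propyl}-5,7-bis(benzyloxy)-2-[3,4,5-tris(benzyloxy)phenyl]chroman-3-yl 3,4,5-tris(benzyloxy)benzoate
Conditions: Et3N, DMAP, CH2Cl2, rt → 40 °C
Reagents that add atoms: none
Why: DMAP-mediated double acylation; the two gallates are identical, so both secondary alcohols can be esterified together with the acid chloride used in step 3.

Step 17
Reactants: 25 (the heptadeca-O-benzyl bis-gallate of step 16)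
Product: 26 CNP0155034.2, (2R,3R)-5,7-dihydroxy-8-{(1R,2R)-2-(3,4,5-trihydroxybenzoyloxy)-1-(3,4,5-trihydroxyphenyl)-3-(2,4,6-trihydroxyphenyl)propyl}-2-(3,4,5-trihydroxyphenyl)chroman-3-yl 3,4,5-trihydroxybenzoate
Conditions: H2 (1 atm), Pd(OH)2/C, THF–MeOH, rt
Reagents that add atoms: none
Why: Hydrogenolysis of the 17 benzyl ethers under neutral conditions should leave the gallate esters, the O1–C2 linkage and the four stereocentres untouched, as is usual for benzylated flavan-3-ol gallates.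

**Compound list**

1 | 3,5-bis(benzyloxy)phenol | Oc1cc(OCc2ccccc2)cc(OCc2ccccc2)c1 | starting material
2 | allyl bromide | C=CCBr | starting material
3 | 1-(allyloxy)-3,5-bis(benzyloxy)benzene | C=CCOc1cc(OCc2ccccc2)cc(OCc2ccccc2)c1 | intermediate
4 | 2-allyl-3,5-bis(benzyloxy)phenol | C=CCc1c(O)cc(OCc2ccccc2)cc1OCc1ccccc1 | intermediate
5 | 3,4,5-tris(benzyloxy)benzoyl chloride | O=C(Cl)c1cc(OCc2ccccc2)c(OCc2ccccc2)c(OCc2ccccc2)c1 | starting material
6 | 2-allyl-3,5-bis(benzyloxy)phenyl 3,4,5-tris(benzyloxy)benzoate | C=CCc1c(OC(=O)c2cc(OCc3ccccc3)c(OCc3ccccc3)c(OCc3ccccc3)c2)cc(OCc2ccccc2)cc1OCc1ccccc1 | intermediate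
7 | 3,5-bis(benzyloxy)-2-(2,3-dihydroxypropyl)phenyl 3,4,5-tris(benzyloxy)benzoate (racemic) | OCC(O)Cc1c(OC(=O)c2cc(OCc3ccccc3)c(OCc3ccccc3)c(OCc3ccccc3)c2)cc(OCc2ccccc2)cc1OCc1ccccc1 | intermediate (not isolated)
8 | 3,5-bis(benzyloxy)-2-(2-oxoethyl)phenyl 3,4,5-tris(benzyloxy)benzoate | O=CCc1c(OC(=O)c2cc(OCc3ccccc3)c(OCc3ccccc3)c(OCc3ccccc3)c2)cc(OCc2ccccc2)cc1OCc1ccccc1 | intermediate
9 | 5,7-bis(benzyloxy)-2-[3,4,5-tris(benzyloxy)phenyl]-4H-chromene | c1ccccc1COc1cc(OCc2ccccc2)c2c(c1)OC(=CC2)c1cc(OCc2ccccc2)c(OCc2ccccc2)c(OCc2ccccc2)c1 | intermediate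
10 | (isopinocampheyl)borane carrying the flavan-3-yl group of 11 on boron (boron in place of the 3-OH of 11, same spatial arrangement) | C[C@H]1[C@H](B[C@H]3Cc4c(OCc5ccccc5)cc(OCc5ccccc5)cc4O[C@@H]3c3cc(OCc4ccccc4)c(OCc4ccccc4)c(OCc4ccccc4)c3)C[C@@H]2C[C@H]1C2(C)C | intermediate (not isolated)
11 | (2R,3S)-5,7-bis(benzyloxy)-2-[3,4,5-tris(benzyloxy)phenyl]chroman-3-ol | c1ccccc1COc1cc(OCc2ccccc2)c2c(c1)O[C@H](c1cc(OCc3ccccc3)c(OCc3ccccc3)c(OCc3ccccc3)c1)[C@@H](O)C2 | intermediate
12 | (2R)-5,7-bis(benzyloxy)-2-[3,4,5-tris(benzyloxy)phenyl]chroman-3-one | c1ccccc1COc1cc(OCc2ccccc2)c2c(c1)O[C@H](c1cc(OCc3ccccc3)c(OCc3ccccc3)c(OCc3ccccc3)c1)C(=O)C2 | intermediate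
13 | (2R,3R)-5,7-bis(benzyloxy)-2-[3,4,5-tris(benzyloxy)phenyl]chroman-3-ol | c1ccccc1COc1cc(OCc2ccccc2)c2c(c1)O[C@H](c1cc(OCc3ccccc3)c(OCc3ccccc3)c(OCc3ccccc3)c1)[C@H](O)C2 | intermediate
14 | (2R,3R)-8-bromo-5,7-bis(benzyloxy)-2-[3,4,5-tris(benzyloxy)phenyl]chroman-3-ol | c1ccccc1COc1cc(OCc2ccccc2)c2c(c1Br)O[C@H](c1cc(OCc3ccccc3)c(OCc3ccccc3)c(OCc3ccccc3)c1)[C@H](O)C2 | intermediate
15 | tert-butyl{[(2R,3R)-8-bromo-5,7-bis(benzyloxy)-2-[3,4,5-tris(benzyloxy)phenyl]chroman-3-yl]oxy}dimethylsilane | c1ccccc1COc1cc(OCc2ccccc2)c2c(c1Br)O[C@H](c1cc(OCc3ccccc3)c(OCc3ccccc3)c(OCc3ccccc3)c1)[C@H](O[Si](C)(C)C(C)(C)C)C2 | intermediate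
16 | 3,4,5-tris(benzyloxy)benzaldehyde | O=Cc1cc(OCc2ccccc2)c(OCc2ccccc2)c(OCc2ccccc2)c1 | starting material
17 | vinylmagnesium bromide | C=C[Mg]Br | starting material
18 | 1-[3,4,5-tris(benzyloxy)phenyl]prop-2-en-1-ol (racemic) | C=CC(O)c1cc(OCc2ccccc2)c(OCc2ccccc2)c(OCc2ccccc2)c1 | intermediate
19 | 1,3,5-tris(benzyloxy)benzene | c1ccccc1COc1cc(OCc2ccccc2)cc(OCc2ccccc2)c1 | starting material
20 | (E)-1-[3,4,5-tris(benzyloxy)phenyl]-3-[2,4,6-tris(benzyloxy)phenyl]prop-1-ene | C(/C=C/c1cc(OCc2ccccc2)c(OCc2ccccc2)c(OCc2ccccc2)c1)c1c(OCc2ccccc2)cc(OCc2ccccc2)cc1OCc1ccccc1 | intermediate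
21 | (2R,3R)-2-[3,4,5-tris(benzyloxy)phenyl]-3-[2,4,6-tris(benzyloxy)benzyl]oxirane | C(c1c(OCc2ccccc2)cc(OCc2ccccc2)cc1OCc1ccccc1)[C@H]1O[C@@H]1c1cc(OCc2ccccc2)c(OCc2ccccc2)c(OCc2ccccc2)c1 | intermediate
22 | 8-lithio derivative of 15 (lithium in place of bromine) | c1ccccc1COc1cc(OCc2ccccc2)c2c(c1[Li])O[C@H](c1cc(OCc3ccccc3)c(OCc3ccccc3)c(OCc3ccccc3)c1)[C@H](O[Si](C)(C)C(C)(C)C)C2 | intermediate (not isolated)
23 | (1R,2R)-1-{(2R,3R)-5,7-bis(benzyloxy)-3-[(tert-butyldimethylsilyl)oxy]-2-[3,4,5-tris(benzyloxy)phenyl]chroman-8-yl}-1-[3,4,5-tris(benzyloxy)phenyl]-3-[2,4,6-tris(benzyloxy)phenyl]propan-2-ol | O[C@H](Cc1c(OCc2ccccc2)cc(OCc2ccccc2)cc1OCc1ccccc1)[C@H](c1cc(OCc2ccccc2)c(OCc2ccccc2)c(OCc2ccccc2)c1)c1c(OCc2ccccc2)cc(OCc2ccccc2)c2c1O[C@H](c1cc(OCc3ccccc3)c(OCc3ccccc3)c(OCc3ccccc3)c1)[C@H](O[Si](C)(C)C(C)(C)C)C2 | intermediate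
24 | (2R,3R)-8-{(1R,2R)-2-hydroxy-1-[3,4,5-tris(benzyloxy)phenyl]-3-[2,4,6-tris(benzyloxy)phenyl]propyl}-5,7-bis(benzyloxy)-2-[3,4,5-tris(benzyloxy)phenyl]chroman-3-ol | O[C@H](Cc1c(OCc2ccccc2)cc(OCc2ccccc2)cc1OCc1ccccc1)[C@H](c1cc(OCc2ccccc2)c(OCc2ccccc2)c(OCc2ccccc2)c1)c1c(OCc2ccccc2)cc(OCc2ccccc2)c2c1O[C@H](c1cc(OCc3ccccc3)c(OCc3ccccc3)c(OCc3ccccc3)c1)[C@H](O)C2 | intermediate
25 | bis[3,4,5-tris(benzyloxy)benzoate] of 24 (heptadeca-O-benzyl derivative of the target) | O=C(O[C@H](Cc1c(OCc2ccccc2)cc(OCc2ccccc2)cc1OCc1ccccc1)[C@H](c1cc(OCc2ccccc2)c(OCc2ccccc2)c(OCc2ccccc2)c1)c1c(OCc2ccccc2)cc(OCc2ccccc2)c2c1O[C@H](c1cc(OCc3ccccc3)c(OCc3ccccc3)c(OCc3ccccc3)c1)[C@H](OC(=O)c1cc(OCc3ccccc3)c(OCc3ccccc3)c(OCc3ccccc3)c1)C2)c1cc(OCc2ccccc2)c(OCc2ccccc2)c(OCc2ccccc2)c1 | intermediate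
26 | CNP0155034.2 | O=C(O[C@H](Cc1c(O)cc(O)cc1O)[C@H](c1cc(O)c(O)c(O)c1)c1c(O)cc(O)c2c1O[C@H](c1cc(O)c(O)c(O)c1)[C@H](OC(=O)c1cc(O)c(O)c(O)c1)C2)c1cc(O)c(O)c(O)c1 | target

**Step count and risks**

Total steps: 17 (steps 1–10 on the flavan unit, steps 11–13 on the epoxide, steps 14–17 after the union). Longest linear sequence: 14 steps (steps 1–10 and 14–17).

Steps most likely to fail:

1. Step 5 (titanium ring closure). The ketyl of the enolizable arylacetaldehyde may couple with a second molecule or the aldehyde may self-condense before it reaches the ester; the aryl ester may be cleaved reductively; the acid-labile enol ether may be hydrolysed or isomerized by the Lewis-acidic titanium salts. The fallback replaces reductive coupling by carbonyl methylenation and olefin metathesis and sets out from 6. Methylenation of the aryl ester with the Tebbe reagent Cp2Ti(μ-Cl)(μ-CH2)AlMe2 (THF–pyridine, −40 °C → rt) should give 2-allyl-3,5-bis(benzyloxy)phenyl 1-[3,4,5-tris(benzyloxy)phenyl]vinyl ether F1. Ring-closing metathesis of F1 between the enol ether and allyl alkenes with the second-generation Grubbs catalyst (toluene, 80 °C) then forms the C2=C3 bond with loss of ethylene, and the route is rejoined at 9.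

2. Step 14 (fragment union). The Lewis acid may ionize or rearrange the electron-rich aryl epoxide (hydride shift to a ketone) before C–C bond formation, with loss of regio- and stereocontrol; the basic aryllithium may instead remove a benzylic proton next to the epoxide; the doubly ortho-substituted aryllithium may react too slowly. The fallback uses an electrophilic aromatic substitution without any organometallic and sets out from 13. Acylation of 13 with 5 (Et3N, DMAP, CH2Cl2) gives (2R,3R)-5,7-bis(benzyloxy)-2-[3,4,5-tris(benzyloxy)phenyl]chroman-3-yl 3,4,5-tris(benzyloxy)benzoate F2. A Friedel–Crafts opening of epoxide 21 by the free C8–H of F2 (used in excess) in (CF3)2CHOH at 0 °C → rt, with attack anti to the epoxide oxygen at the benzylic carbon, should then give the 8-alkylated mono-gallate (2R,3R)-8-{(1R,2R)-2-hydroxy-1-[3,4,5-tris(benzyloxy)phenyl]-3-[2,4,6-tris(benzyloxy)phenyl]propyl}-5,7-bis(benzyloxy)-2-[3,4,5-tris(benzyloxy)phenyl]chroman-3-yl 3,4,5-tris(benzyloxy)benzoate F3. Acylation of the remaining alcohol of F3 with 5 rejoins the route at 25, and steps 9, 10 and 15 fall away.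

3. Step 6 (asymmetric hydroboration). The bulky chiral borane may add slowly or with poor face selectivity to the flavene, which would erode the configuration at C2 that steps 7 and 8 only carry forward. The fallback sets both centres later by catalysis and sets out from 9. Hydroboration with BH3·SMe2 (THF, 0 °C) gives the racemic trans-configured 3-borylflavan F4, which NaOH/H2O2 oxidizes to racemic trans-5,7-bis(benzyloxy)-2-[3,4,5-tris(benzyloxy)phenyl]chroman-3-ol F5. Dess–Martin oxidation gives racemic 5,7-bis(benzyloxy)-2-[3,4,5-tris(benzyloxy)phenyl]chroman-3-one F6. A Noyori-type asymmetric transfer hydrogenation under dynamic kinetic resolution (RuCl(p-cymene)[(R,R)-TsDPEN] or its (S,S) antipode, whichever a trial on F6 shows to deliver the 3R carbinol; HCO2H–Et3N, rt) then exploits the base-labile C2 centre to reduce one rapidly equilibrating enantiomer to the cis alcohol, rejoining the route at 13.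

**Further compounds**

F1 | step 5 | 2-allyl-3,5-bis(benzyloxy)phenyl 1-[3,4,5-tris(benzyloxy)phenyl]vinyl ether | C=CCc1c(OC(=C)c2cc(OCc3ccccc3)c(OCc3ccccc3)c(OCc3ccccc3)c2)cc(OCc2ccccc2)cc1OCc1ccccc1
F2 | step 14 | (2R,3R)-5,7-bis(benzyloxy)-2-[3,4,5-tris(benzyloxy)phenyl]chroman-3-yl 3,4,5-tris(benzyloxy)benzoate | c1ccccc1COc1cc(OCc2ccccc2)c2c(c1)O[C@H](c1cc(OCc3ccccc3)c(OCc3ccccc3)c(OCc3ccccc3)c1)[C@H](OC(=O)c1cc(OCc3ccccc3)c(OCc3ccccc3)c(OCc3ccccc3)c1)C2
F3 | step 14 | (2R,3R)-8-{(1R,2R)-2-hydroxy-1-[3,4,5-tris(benzyloxy)phenyl]-3-[2,4,6-tris(benzyloxy)phenyl]propyl}-5,7-bis(benzyloxy)-2-[3,4,5-tris(benzyloxy)phenyl]chroman-3-yl 3,4,5-tris(benzyloxy)benzoate | O[C@H](Cc1c(OCc2ccccc2)cc(OCc2ccccc2)cc1OCc1ccccc1)[C@H](c1cc(OCc2ccccc2)c(OCc2ccccc2)c(OCc2ccccc2)c1)c1c(OCc2ccccc2)cc(OCc2ccccc2)c2c1O[C@H](c1cc(OCc3ccccc3)c(OCc3ccccc3)c(OCc3ccccc3)c1)[C@H](OC(=O)c1cc(OCc3ccccc3)c(OCc3ccccc3)c(OCc3ccccc3)c1)C2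
F4 | step 6 | racemic trans-3-boryl-5,7-bis(benzyloxy)-2-[3,4,5-tris(benzyloxy)phenyl]chroman (both enantiomers, not isolated) | c1ccccc1COc1cc(OCc2ccccc2)c2c(c1)O[C@H](c1cc(OCc3ccccc3)c(OCc3ccccc3)c(OCc3ccccc3)c1)[C@@H](B)C2.c1ccccc1COc1cc(OCc2ccccc2)c2c(c1)O[C@@H](c1cc(OCc3ccccc3)c(OCc3ccccc3)c(OCc3ccccc3)c1)[C@H](B)C2
F5 | step 6 | racemic trans-5,7-bis(benzyloxy)-2-[3,4,5-tris(benzyloxy)phenyl]chroman-3-ol (both enantiomers) | c1ccccc1COc1cc(OCc2ccccc2)c2c(c1)O[C@H](c1cc(OCc3ccccc3)c(OCc3ccccc3)c(OCc3ccccc3)c1)[C@@H](O)C2.c1ccccc1COc1cc(OCc2ccccc2)c2c(c1)O[C@@H](c1cc(OCc3ccccc3)c(OCc3ccccc3)c(OCc3ccccc3)c1)[C@H](O)C2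
F6 | step 6 | racemic 5,7-bis(benzyloxy)-2-[3,4,5-tris(benzyloxy)phenyl]chroman-3-one | c1ccccc1COc1cc(OCc2ccccc2)c2c(c1)OC(c1cc(OCc3ccccc3)c(OCc3ccccc3)c(OCc3ccccc3)c1)C(=O)C2
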